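**Retrosynthetic overview**
1. Target 8 ⇒ pyrrole ester 6: the 5-acetyl group goes on last, by Vilsmeier–Haack acylation of the only free pyrrole carbon.
2. 6 ⇒ keto ester 2 + nitroalkene 3 + NH3. The key C3–C4 bond joins two carbons that are each α to a carbonyl-level carbon (C2, C5) and would normally both be nucleophilic. Nitroalkene 3 reverses the polarity at C4: it acts as an α-carbonyl cation (enolonium) equivalent, with the nitro carbon as the masked carbonyl-level C5.
3. In the same flask the enamine nitrogen closes onto the aci-nitro carbon and water and HNO leave. The pyrrole is the only ring formed; both indoles are bought intact.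
4. 2 ⇒ 1 by carboxylate methylation.

Assumption: the target has no stereocentre and no stereogenic double bond, so there is no enantiomer to select and the route gives the one achiral compound. Compounds 1 and 3 are taken as bought catalogue materials.

**Step 1**
Reactants: 1 3-(1H-indol-3-yl)-2-oxopropanoic acid (indole-3-pyruvic acid)
Product: 2 methyl 3-(1H-indol-3-yl)-2-oxopropanoate
Conditions: MeI (1.1 equiv), KHCO3 (1.0 equiv), DMF, 0 °C to rt, Ar
Reagents that add atoms: iodomethane, CI
Why: SN2 O-alkylation of the carboxylate; one equivalent of the weak base KHCO3 ionises only the carboxylic acid, not the enol OH or the indole NH, so MeI methylates the carboxylate alone, and no stereocentre is formed.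

**Step 2**
Reactants: 2 methyl 3-(1H-indol-3-yl)-2-oxopropanoate; 3 3-[(E)-2-nitroethenyl]-1H-indole
Product: 6 methyl 3,4-di(1H-indol-3-yl)-1H-pyrrole-2-carboxylate, via enamine 4 (not isolated), via nitro adduct 5 (not isolated)
Conditions: NH4OAc (5 equiv), MeOH, rt, 1 h; then 3 (1.1 equiv), AcOH, 65 °C, Ar
Reagents that add atoms: ammonium acetate, CC(=O)[O-].[NH4+]
Why: Proposed new method: the primary enamine 4, formed from the α-keto ester and NH4OAc, is nucleophilic at its indolyl-bearing β-carbon and adds to the acid-activated nitroalkene 3 (the enolonium equivalent) to make the C3–C4 bond; the enamine nitrogen of adduct 5 then attacks the aci-nitro carbon and water and HNO are lost to give the aromatic pyrrole, so the closest known reaction type is the Grob–Camenisch nitroalkene–enaminone pyrrole synthesis (three-component form with 1,3-dicarbonyls and amines), extended here to an α-keto ester; the transient stereocentre of 5 is lost on aromatisation.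

**Step 3**
Reactants: 6 methyl 3,4-di(1H-indol-3-yl)-1H-pyrrole-2-carboxylate
Product: 8 methyl 5-acetyl-3,4-di(1H-indol-3-yl)-1H-pyrrole-2-carboxylate, via iminium salt 7 (not isolated)
Conditions: DMA (3 equiv), POCl3 (1.5 equiv), ClCH2CH2Cl, 0 °C to 60 °C; then aq. NaOAc, 60 °C
Reagents that add atoms: N,N-dimethylacetamide, CC(=O)N(C)C; water, O
Why: Vilsmeier–Haack acylation; the chloroiminium ion attacks C5, the only free pyrrole carbon, which is an α-position further activated by the 4-indolyl donor, while C2 of a 3-substituted indole reacts much more slowly and the NH groups are not acylated without base; hydrolysis of iminium salt 7 gives the ketone and no stereocentre is formed.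

**Compound list**
1 | 3-(1H-indol-3-yl)-2-oxopropanoic acid (indole-3-pyruvic acid) | O=C(O)C(=O)Cc1c[nH]c2ccccc12 | starting material
2 | methyl 3-(1H-indol-3-yl)-2-oxopropanoate (drawn as keto form, largely enolised) | COC(=O)C(=O)Cc1c[nH]c2ccccc12 | intermediate
3 | 3-[(E)-2-nitroethenyl]-1H-indole | [O-][N+](=O)/C=C/c1c[nH]c2ccccc12 | starting material
4 | methyl (Z)-2-amino-3-(1H-indol-3-yl)prop-2-enoate (formed in the flask) | COC(=O)/C(N)=C/c1c[nH]c2ccccc12 | intermediate
5 | methyl 2-amino-3,4-di(1H-indol-3-yl)-5-nitropent-2-enoate (formed in the flask; racemic, alkene geometry not defined) | COC(=O)C(N)=C(c1c[nH]c2ccccc12)C(C[N+](=O)[O-])c1c[nH]c2ccccc12 | intermediate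
6 | methyl 3,4-di(1H-indol-3-yl)-1H-pyrrole-2-carboxylate | COC(=O)c1[nH]cc(-c2c[nH]c3ccccc23)c1-c1c[nH]c2ccccc12 | intermediate
7 | methyl 5-[1-(dimethyliminio)ethyl]-3,4-di(1H-indol-3-yl)-1H-pyrrole-2-carboxylate chloride (formed in the flask) | COC(=O)c1[nH]c(C(C)=[N+](C)C)c(-c2c[nH]c3ccccc23)c1-c1c[nH]c2ccccc12.[Cl-] | intermediate
8 | methyl 5-acetyl-3,4-di(1H-indol-3-yl)-1H-pyrrole-2-carboxylate | COC(=O)c1[nH]c(C(C)=O)c(-c2c[nH]c3ccccc23)c1-c1c[nH]c2ccccc12 | target

**Totals**
Total step count: 3. Longest linear sequence: 3 steps (1 → 2 → 6 → 8).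

**Steps most likely to fail, with fallbacks**

Step 2 (highest risk). Nitroalkene 3 is a push–pull, only moderately electrophilic acceptor, the primary enamine 4 has no precedent as the carbon donor, and free ammonia can divert either partner. The fallback sets out from 2 (with 3) and comes back at 6. It takes ammonia out of the C–C bond formation and closes the ring by a different reaction. The enol of 2 is added to 3 under tertiary-amine catalysis (10 mol % Et3N, THF, rt) and methyl 3,4-di(1H-indol-3-yl)-5-nitro-2-oxopentanoate F1 is isolated. A reductive Nef reaction (aq. TiCl3, NH4OAc buffer, THF, rt) unmasks the nitro carbon to give the 1,4-keto aldehyde methyl 3,4-di(1H-indol-3-yl)-2,5-dioxopentanoate F2. Paal–Knorr condensation (NH4OAc, AcOH, 60 °C) then gives 6.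

Step 3. The risk is regiochemistry: acylation at an indole C2 or nitrogen could compete with pyrrole C5. The fallback sets out from 2 and comes back at 8. It uses no electrophilic substitution: the acetyl group arrives with the nitroalkene and the nitro nitrogen becomes the ring nitrogen. Knoevenagel condensation of indole-3-carbaldehyde with nitroacetone (piperidinium acetate, i-PrOH, rt) gives 4-(1H-indol-3-yl)-3-nitrobut-3-en-2-one F3. Et3N-catalysed Michael addition of 2 gives methyl 3,4-di(1H-indol-3-yl)-5-nitro-2,6-dioxoheptanoate F4. Ammonia must be kept out here, because an enamine nitrogen on C2 would close onto the acetyl carbonyl and give a 5-nitro-1,4-dihydropyridine. Instead Bu3P/PhSSPh (THF, rt; Barton deoxygenation of a secondary nitro group) gives the NH-ketimine methyl 5-imino-3,4-di(1H-indol-3-yl)-2,6-dioxoheptanoate F5. Its nitrogen can only reach the C2 ketone through a five-membered ring, and loss of water gives 8.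

Step 1 (lowest risk). The keto acid and its ester are air- and base-sensitive (enol O-methylation, aldol self-condensation). The fallback sets out from 1 and comes back at 6. It postpones the esterification until the sensitive pyruvate unit is gone. The annulation of step 2 is run on 1 itself (NH4OAc, MeOH/AcOH, 3, 65 °C). It passes through (Z)-2-amino-3-(1H-indol-3-yl)prop-2-enoic acid F6 and 2-amino-3,4-di(1H-indol-3-yl)-5-nitropent-2-enoic acid F7 to give 3,4-di(1H-indol-3-yl)-1H-pyrrole-2-carboxylic acid F8. This robust acid is then methylated (MeI, KHCO3, DMF) to 6.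

**Further compounds**
F1 | step 2 | methyl 3,4-di(1H-indol-3-yl)-5-nitro-2-oxopentanoate (mixture of diastereomers) | COC(=O)C(=O)C(c1c[nH]c2ccccc12)C(C[N+](=O)[O-])c1c[nH]c2ccccc12
F2 | step 2 | methyl 3,4-di(1H-indol-3-yl)-2,5-dioxopentanoate (mixture of diastereomers) | COC(=O)C(=O)C(c1c[nH]c2ccccc12)C(C=O)c1c[nH]c2ccccc12
F3 | step 3 | 4-(1H-indol-3-yl)-3-nitrobut-3-en-2-one (drawn E; geometry of no consequence) | CC(=O)/C(=C\c1c[nH]c2ccccc12)[N+](=O)[O-]
F4 | step 3 | methyl 3,4-di(1H-indol-3-yl)-5-nitro-2,6-dioxoheptanoate (mixture of diastereomers) | COC(=O)C(=O)C(c1c[nH]c2ccccc12)C(c1c[nH]c2ccccc12)C(C(C)=O)[N+](=O)[O-]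
F5 | step 3 | methyl 5-imino-3,4-di(1H-indol-3-yl)-2,6-dioxoheptanoate (mixture of diastereomers) | COC(=O)C(=O)C(c1c[nH]c2ccccc12)C(c1c[nH]c2ccccc12)C(=N)C(C)=O
F6 | step 1 | (Z)-2-amino-3-(1H-indol-3-yl)prop-2-enoic acid | N/C(=C\c1c[nH]c2ccccc12)C(=O)O
F7 | step 1 | 2-amino-3,4-di(1H-indol-3-yl)-5-nitropent-2-enoic acid (racemic) | NC(C(=O)O)=C(c1c[nH]c2ccccc12)C(C[N+](=O)[O-])c1c[nH]c2ccccc12
F8 | step 1 | 3,4-di(1H-indol-3-yl)-1H-pyrrole-2-carboxylic acid | O=C(O)c1[nH]cc(-c2c[nH]c3ccccc23)c1-c1c[nH]c2ccccc12
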